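When I sat down with the earlier runs I wanted one number that says where a flask of Q and G stops, and what share of that stop is J; zeta and eta were still to be made.

all flasks: Q 39 mM; E 0.29 mM
- ash: G 23 mM; Z 2.2 mM; run made earlier
- oak: G 37 mM; Z 2.2 mM; run made earlier
- cedar: G 42.9 mM; Z 1.8 mM; run made earlier
- zeta: G 30.0 mM; Z 1.2 mM; time 10 min
- eta: G 42.9 mM; Z 2.2 mM; time 5.0 min

| run | time / min | J / % | Q / % |
|---|---|---|---|
| ash | 1.00 | 14.3 | 79.5 |
| ash | 2.00 | 21.7 | 69.6 |
| ash | 3.00 | 24.2 | 63.8 |
| ash | 4.00 | 25.5 | 59.5 |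
| ash | 5.00 | 26.3 | 57.9 |
| oak | 0.417 | 11.9 | 83.8 |
| oak | 0.833 | 20.3 | 73.8 |
| oak | 1.33 | 25.0 | 63.9 |
| oak | 2.50 | 33.4 | 50.4 |
| oak | 5.00 | 39.3 | 40.5 |
| cedar | 0.417 | 13.5 | 81.6 |
| cedar | 0.833 | 21.8 | 68.6 |
| cedar | 1.33 | 29.7 | 58.9 |
| cedar | 2.50 | 37.2 | 45.0 |
| cedar | 5.00 | 42.8 | 33.1 |

(each reading ± 0.5 percentage points)



- the winner by amount of J, in percent of the Q charged; "neither" if no more than 2 percentage points parts them (zeta / eta / neither)
- how much J is there at the end, in percent of the Q charged: zeta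
- how much J is there at the end, in percent of the Q charged: eta

I followed the cedar run in slow motion. In the first instants, at 0.417 min, Q had lost 18.4% and J made up 73.4% of that loss, so something besides J was forming from the start. In the middle, at 2.50 min, I divided the Q reacted by cQ·cG, counting one G per Q, and read 0.0570 mM⁻¹. At the last reading, 5.00 min, the same division gave 0.120 mM⁻¹, twice the middle value, and this reaction quotient, reacted Q over cQ·cG, became my stall quotient. By then the share of J in the lost Q had sunk to 64.0%. The ash and oak runs gave 0.110 mM⁻¹ and 0.106 mM⁻¹ at their last readings, with quite different G charges, so I kept one G per Q.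

Of Q and G, G is the limiting reagent in zeta, 30.0 mM against 39 mM of Q. Setting zeta's quotient equal to the stall quotient gave 20.6 mM of Q reacted and J at 33.9%, which I took as a low figure, since the quotient was still climbing in cedar. Eta has cedar's charges and time, with Z at 2.2 mM instead of 1.8 mM, so the same reckoning returned cedar's J, 42.8%, and I chose eta.

The forecast gave 34.5% for zeta, 43.3% for eta and eta as winner: “Eta is essentially cedar with slightly more Z”. It counted about 1.35 G per Q where I counted one, and its zeta figure stands above mine.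

The flasks gave 36.3% in zeta and 43.0% in eta, so eta won by 6.7 percentage points.

    Q + G ⇌ J (K = 110 M⁻¹, k = 9.60 M⁻¹ min⁻¹)
    Q + G ⇌ L (K = 62.0 M⁻¹, k = 3.00 M⁻¹ min⁻¹)
    J + Z ⇌ L + Z, rate k3*[Z]*[J] forward; the back reaction follows from the equilibrium constant (k = 170 M⁻¹ min⁻¹)
    Z + E → D (k = 1.40 × 10⁵ M⁻¹ min⁻¹)

Zeta's own quotient at 10.0 min, from Q 43.7% and G 26.8% of its charge, came to 0.160 mM⁻¹, above the carried 0.120 mM⁻¹, and its J stood above my reckoning. The neighbouring flask is zeta with 160 mM of Q, so G came to 0.187 equiv to Q. The carried quotient and J share put its Q reacted at 28.2 mM, leaving 82.4% of its Q and giving J 11.3%. That flask held Q 82.0%, G 4.24% of its charge and J 11.5% at 10.0 min.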